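**Retrosynthetic overview** (neomanoalide numbering: C1 lactone C=O, C4 stereocentre, C6=C7(CH2OH), C10=C11)
1. The butenolide is the only ring made and is closed last, by lactonisation of a (2Z)-4-hydroxy-enoate obtained from syn-carbocupration of ynoate 14; the cyclohexene ring is bought in dihydro-β-ionone.
2. C9–C10 is cut to acid 12 and E-vinyl iodide 3 (decarboxylative sp3–sp2 coupling).
3. Key step: the C8–C9 bond and the 6Z trisubstituted alkene come from a Johnson–Claisen [3,3] rearrangement of allylic alcohol 10.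
4. 10 comes from aldehyde 8 and vinyl bromide 9; C4 is carried unchanged from (R)-α-hydroxy-γ-butyrolactone.

Assumption: bromide 9 and Bu3SnCH2OMOM are bought as catalogue reagents (9 is otherwise one silylation from 2-bromoallyl alcohol). TBS = tert-butyldimethylsilyl, MOM = methoxymethyl.

**Step 1**
Reactants: 1, dihydro-β-ionone
Product: 2, 2-(but-3-yn-1-yl)-1,3,3-trimethylcyclohex-1-ene
Conditions: LDA, THF, −78 °C; ClP(O)(OEt)2, −78 °C to rt; LDA (2.3 equiv), −78 °C to rt
Reagents that add atoms: none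
Why: Kinetic enolisation at the methyl group, enol phosphate formation and base-induced elimination give the terminal alkyne (Negishi methyl ketone → alkyne synthesis).

**Step 2**
Reactants: 2
Product: 3, 2-[(3E)-4-iodo-3-methylbut-3-en-1-yl]-1,3,3-trimethylcyclohex-1-ene
Conditions: Me3Al, Cp2ZrCl2 (cat.), CH2Cl2, 0 °C to rt; then I2, THF, −30 to 0 °C
Reagents that add atoms: trimethylaluminium, C[Al](C)C; iodine, II
Why: Zr-catalysed syn-methylalumination (Negishi carboalumination) followed by iodinolysis with retention fixes the E-trisubstituted C10=C11 geometry.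

**Step 3**
Reactants: 4, (R)-α-hydroxy-γ-butyrolactone
Product: 5, (3R)-3-(TBSO)oxolan-2-one
Conditions: TBSCl, imidazole, DMF, rt
Reagents that add atoms: TBSCl, CC(C)(C)[Si](C)(C)Cl
Why: Standard silylation of the secondary alcohol; the purchased stereocentre (future C4) is not touched.

**Step 4**
Reactants: 5
Product: 6, (3R)-3-(TBSO)oxolan-2-ol (anomer mixture)
Conditions: DIBAL-H, CH2Cl2, −78 °C
Reagents that add atoms: none
Why: Partial reduction of the lactone stops at the lactol at low temperature.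

**Step 5**
Reactants: 6
Product: 7, (3R)-3-(TBSO)pent-4-yn-1-ol
Conditions: dimethyl (1-diazo-2-oxopropyl)phosphonate, K2CO3, MeOH, 0 °C to rt
Reagents that add atoms: Ohira–Bestmann reagent, CC(=O)C(=[N+]=[N-])P(=O)(OC)OC
Why: Seyferth–Gilbert/Ohira–Bestmann homologation of the open hydroxy-aldehyde form of the lactol gives the terminal alkyne and frees the primary alcohol.

**Step 6**
Reactants: 7
Product: 8, (3R)-3-(TBSO)pent-4-ynal
Conditions: Dess–Martin periodinane, NaHCO3, CH2Cl2, 0 °C to rt; used crude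
Reagents that add atoms: none
Why: Buffered, non-basic oxidation avoids β-elimination of the silyloxy group.

**Step 7**
Reactants: 8; 9, [(2-bromoprop-2-en-1-yl)oxy](tert-butyl)dimethylsilane
Product: 10, (5R)-5-(TBSO)-2-(TBSOCH2)hept-1-en-6-yn-3-ol (C3 epimers)
Conditions: CrCl2 (4 equiv), NiCl2 (2 mol %), DMF, rt
Reagents that add atoms: none
Why: Nozaki–Hiyama–Kishi alkenylation is aldehyde-selective and non-basic, so the alkyne C–H and the β-silyloxy aldehyde survive; the new C3 carbinol is unselective but is destroyed in Step 8.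

**Step 8**
Reactants: 10
Product: 11, ethyl (4Z,7R)-7-(TBSO)-4-(TBSOCH2)non-4-en-8-ynoate
Conditions: MeC(OEt)3 (excess), EtCO2H (cat.), 140 °C, EtOH distilled off
Reagents that add atoms: triethyl orthoacetate, CC(OCC)(OCC)OCC
Why: Johnson–Claisen [3,3]-sigmatropic rearrangement through a chair with the carbinol substituent equatorial forms C8–C9 and puts CH2OTBS cis to the C5 chain (6Z), and both C3 epimers converge.

**Step 9**
Reactants: 11
Product: 12, (4Z,7R)-7-(TBSO)-4-(TBSOCH2)non-4-en-8-ynoic acid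
Conditions: LiOH, THF/MeOH/H2O, rt
Reagents that add atoms: lithium hydroxide, [Li+].[OH-]
Why: Simple saponification of the unhindered ethyl ester; silyl ethers and the alkyne are stable.

**Step 10**
Reactants: 12; 3
Product: 13, (3R,5Z,9E)-3-(TBSO)-6-(TBSOCH2)-10-methyl-12-(2,6,6-trimethylcyclohex-1-en-1-yl)dodeca-5,9-dien-1-yne
Conditions: N-hydroxyphthalimide, DIC, CH2Cl2, rt; then alkenylzinc from 3 (t-BuLi, Et2O, −78 °C; ZnCl2; 2–3 equiv), Ni(acac)2 (10 mol %), 2,2′-bipyridine (10 mol %), THF/DMF, rt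
Reagents that add atoms: none
Why: Ni-catalysed decarboxylative alkenylation of the redox-active ester couples the primary C9 radical with the alkenylzinc with retention of the E geometry, forming C9–C10.

**Step 11**
Reactants: 13
Product: 14, methyl (4R,6Z,10E)-4-(TBSO)-7-(TBSOCH2)-11-methyl-13-(2,6,6-trimethylcyclohex-1-en-1-yl)trideca-6,10-dien-2-ynoate
Conditions: n-BuLi, THF, −78 °C; ClCO2Me, −78 to 0 °C
Reagents that add atoms: methyl chloroformate, COC(Cl)=O
Why: Acylation of the lithium acetylide installs C1 as the ynoate.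

**Step 12**
Reactants: 14
Product: 15, methyl (2Z,4R,6Z,10E)-4-(TBSO)-3-(MOMOCH2)-7-(TBSOCH2)-11-methyl-13-(2,6,6-trimethylcyclohex-1-en-1-yl)trideca-2,6,10-trienoate
Conditions: Bu3SnCH2OMOM, n-BuLi, THF, −78 °C; CuBr·SMe2 (0.5 equiv); add 14, −78 °C; MeOH/NH4Cl quench at −78 °C
Reagents that add atoms: tributyl[(methoxymethoxy)methyl]stannane, CCCC[Sn](CCCC)(CCCC)COCOC
Why: Syn conjugate addition (carbocupration) of the alkoxymethyl cuprate to the ynoate, protonated cold, places CO2Me cis to C4 as needed for lactonisation.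

**Step 13**
Reactants: 15
Product: 16, (6Z)-neomanoalide
Conditions: 2 M aq. HCl, MeOH/THF, 40 °C
Reagents that add atoms: none
Why: Acid removes both TBS groups and the MOM group, and the freed C4–OH lactonises onto the cis ester to close the butenolide; C4 is not involved in bond breaking, so it stays R.

**Compound list**
1 | dihydro-β-ionone | CC(=O)CCC1=C(C)CCCC1(C)C | starting material
2 | 2-(but-3-yn-1-yl)-1,3,3-trimethylcyclohex-1-ene | C#CCCC1=C(C)CCCC1(C)C | intermediate
3 | 2-[(3E)-4-iodo-3-methylbut-3-en-1-yl]-1,3,3-trimethylcyclohex-1-ene | CC1=C(CC/C(C)=C/I)C(C)(C)CCC1 | intermediate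
4 | (R)-α-hydroxy-γ-butyrolactone | O=C1OCC[C@H]1O | starting material
5 | (3R)-3-(TBSO)oxolan-2-one | O=C1OCC[C@H]1O[Si](C)(C)C(C)(C)C | intermediate
6 | (3R)-3-(TBSO)oxolan-2-ol | OC1OCC[C@H]1O[Si](C)(C)C(C)(C)C | intermediate
7 | (3R)-3-(TBSO)pent-4-yn-1-ol | OCC[C@H](C#C)O[Si](C)(C)C(C)(C)C | intermediate
8 | (3R)-3-(TBSO)pent-4-ynal | O=CC[C@H](C#C)O[Si](C)(C)C(C)(C)C | intermediate
9 | [(2-bromoprop-2-en-1-yl)oxy](tert-butyl)dimethylsilane | C=C(Br)CO[Si](C)(C)C(C)(C)C | starting material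
10 | (5R)-5-(TBSO)-2-(TBSOCH2)hept-1-en-6-yn-3-ol | C=C(CO[Si](C)(C)C(C)(C)C)C(O)C[C@H](C#C)O[Si](C)(C)C(C)(C)C | intermediate
11 | ethyl (4Z,7R)-7-(TBSO)-4-(TBSOCH2)non-4-en-8-ynoate | CCOC(=O)CC/C(CO[Si](C)(C)C(C)(C)C)=C/C[C@H](C#C)O[Si](C)(C)C(C)(C)C | intermediate
12 | (4Z,7R)-7-(TBSO)-4-(TBSOCH2)non-4-en-8-ynoic acid | OC(=O)CC/C(CO[Si](C)(C)C(C)(C)C)=C/C[C@H](C#C)O[Si](C)(C)C(C)(C)C | intermediate
13 | (3R,5Z,9E)-3-(TBSO)-6-(TBSOCH2)-10-methyl-12-(2,6,6-trimethylcyclohex-1-en-1-yl)dodeca-5,9-dien-1-yne | CC1=C(CC/C(C)=C/CC/C(CO[Si](C)(C)C(C)(C)C)=C/C[C@H](C#C)O[Si](C)(C)C(C)(C)C)C(C)(C)CCC1 | intermediate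
14 | methyl (4R,6Z,10E)-4-(TBSO)-7-(TBSOCH2)-11-methyl-13-(2,6,6-trimethylcyclohex-1-en-1-yl)trideca-6,10-dien-2-ynoate | CC1=C(CC/C(C)=C/CC/C(CO[Si](C)(C)C(C)(C)C)=C/C[C@H](C#CC(=O)OC)O[Si](C)(C)C(C)(C)C)C(C)(C)CCC1 | intermediate
15 | methyl (2Z,4R,6Z,10E)-4-(TBSO)-3-(MOMOCH2)-7-(TBSOCH2)-11-methyl-13-(2,6,6-trimethylcyclohex-1-en-1-yl)trideca-2,6,10-trienoate | CC1=C(CC/C(C)=C/CC/C(CO[Si](C)(C)C(C)(C)C)=C/C[C@H](/C(COCOC)=C\C(=O)OC)O[Si](C)(C)C(C)(C)C)C(C)(C)CCC1 | intermediate
16 | (6Z)-neomanoalide, (5R)-4-(hydroxymethyl)-5-[(2Z,6E)-3-(hydroxymethyl)-7-methyl-9-(2,6,6-trimethylcyclohex-1-en-1-yl)nona-2,6-dien-1-yl]furan-2(5H)-one | CC1=C(CC/C(C)=C/CC/C(=C/C[C@H]2OC(=O)C=C2CO)CO)C(C)(C)CCC1 | target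

**Totals**
Total steps: 13. Longest linear sequence: 11 (4 → 16, Steps 3–13).

**Three steps most likely to fail**
1. Step 10: the Ni/radical coupling runs with a free terminal alkyne present and needs excess 3. Fallback: iododecarboxylate 12 (PhI(OAc)2, I2, hν) to the primary iodide, insert zinc and run a Pd-catalysed Negishi coupling with iodide 3.
2. Step 12: the alkoxymethyl cuprate may give E/Z leakage or SN2′ loss of the propargylic silyloxy group. Fallback: build the butenolide by intramolecular Wittig instead, via a C3 ketone (LiCH2OMOM on a Weinreb amide made by opening 5) and reaction of the α-hydroxy ketone with Ph3P=C=C=O.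
3. Step 5: K2CO3/MeOH on the α-silyloxy lactol risks C4 epimerisation or silyl migration. Fallback: reduce 5 to the diol, protect the primary alcohol, oxidise, and make the alkyne by Corey–Fuchs (CBr4/PPh3, then n-BuLi), which avoids basic methanol.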